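Ring A is numbered C1 (quaternary; CO2H and 4-methylpent-3-enyl), C2 (CH bearing bridge carbon B1), C3, C4=C5 (C5 bears CH2OH), C6 (CH bearing B9); the bridge runs B1–B9 from C2 to C6.
Retrosynthesis: the 12-membered ring opens at B8–B9 (sulfone alkylation); the C2 arm is cut at B6=B7 (Still–Gennari) and at B4–B5 with B2=B3 (Johnson–Claisen); C6–B9 goes back to a C4–O allylic ester ([3,3] shift); the C5 CH2OH goes back to an α-iodoenone.
What remains is ring A with a ketone at C4, a 4,4,5-trisubstituted cyclohex-2-enone, which divides at C1–C2 and C5=C6 into an α-formyl ester (C1, C6) and an (E)-hex-3-en-2-one (C2–C5): a Robinson annulation.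
Forward: ring A is made first (step 6), the C6 arm follows, the C2 arm is then grown to B8, and the macrocycle closes last.
Stereochemistry: C1 and C2 come from the amine catalyst in step 6; C6 is relayed from C4 (Luche reduction, Mitsunobu inversion, suprafacial [3,3] shift); the E alkene comes from a chair Claisen transition state, the Z alkene from the Still–Gennari reaction.

Key step: step 6

Abbreviations and assumption: TBS = tert-butyldimethylsilyl, TBDPS = tert-butyldiphenylsilyl, Ts = 4-methylbenzenesulfonyl; one pseudoenantiomer of the cinchona-derived primary amine is assumed to give the (1S,6S) enone by analogy with its additions of 1,3-dicarbonyl compounds to (E)-alk-3-en-2-ones, and a calibration run settles which of the two is used.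

Step 1
Reactants: 1 dimethyl malonate; 2 5-bromo-2-methylpent-2-ene
Product: 3 dimethyl 2-(4-methylpent-3-en-1-yl)malonate
Conditions: NaH, THF/DMF, 0 to 60 °C, excess 1
Reagents that add atoms: none
Why: Malonic ester alkylation (SN2) of the sodium enolate on the primary bromide, with excess malonate to suppress dialkylation.

Step 2
Reactants: 3 dimethyl 2-(4-methylpent-3-en-1-yl)malonate
Product: 4 methyl 6-methylhept-5-enoate
Conditions: LiCl, H2O, DMSO, 160 °C
Reagents that add atoms: none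
Why: Krapcho dealkoxycarbonylation, in which chloride demethylates one ester and the carboxylate loses CO2, under conditions the trisubstituted alkene tolerates.

Step 3
Reactants: 4 methyl 6-methylhept-5-enoate; 5 methyl formate
Product: 6 methyl 2-formyl-6-methylhept-5-enoate (racemic)
Conditions: LiN(iPr)2, THF, −78 °C; then 5, −78 to 0 °C; aq. NH4Cl
Reagents that add atoms: none
Why: Crossed Claisen condensation (C-formylation) of the preformed lithium ester enolate with the non-enolisable formate, giving a configurationally labile 1,3-dicarbonyl donor as the key step requires.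

Step 4
Reactants: 7 3-(TBSO)propan-1-ol
Product: 8 3-(TBSO)propanal
Conditions: TEMPO (cat.), PhI(OAc)2, CH2Cl2, rt
Reagents that add atoms: none
Why: Nitroxyl-catalysed (oxoammonium) oxidation stops at the aldehyde and, being near neutral, should neither cleave the silyl ether nor cause β-elimination.

Step 5
Reactants: 8 3-(TBSO)propanal; 9 1-(triphenylphosphoranylidene)propan-2-one
Product: 10 (3E)-6-(TBSO)hex-3-en-2-one
Conditions: CH2Cl2, rt
Reagents that add atoms: none
Why: Wittig olefination with a ketone-stabilised ylide, which gives the (E)-enone.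

Step 6
Reactants: 6 methyl 2-formyl-6-methylhept-5-enoate; 10 (3E)-6-(TBSO)hex-3-en-2-one
Product: 13 methyl (1S,6S)-6-[2-(TBSO)ethyl]-1-(4-methylpent-3-en-1-yl)-4-oxocyclohex-2-ene-1-carboxylate, via keto aldehyde 11 (not isolated), via ketol 12 (not isolated)
Conditions: 9-amino-9-deoxy-epi-quinine or 9-amino-9-deoxy-epi-quinidine (20 mol %, pseudoenantiomer chosen for the (1S,6S) enone), salicylic acid (40 mol %), toluene, 40 °C, then 60 °C
Reagents that add atoms: none
Why: The primary amine condenses with the methyl ketone of 10 to an iminium ion while the protonated quinuclidine hydrogen-bonds the internally chelated enol of 6, whose fully substituted α-carbon adds to the β-carbon (C1–C2) to give 11; the enamine of the methyl ketone then attacks the now non-enolisable aldehyde in a 6-(enolendo)-exo-trig aldol to 12, and loss of water gives the C5=C6 enone 13. The closest known reaction type is the amine-catalysed Michael addition–aldol condensation (asymmetric Robinson annulation) of α-substituted 1,3-dicarbonyl donors with enones. C2 is set by the iminium face left open by the quinoline unit, and C1 by the enol face presented in the hydrogen-bonded assembly, which should place the ester cis to the C2 side chain. Both enantiomers of the labile donor react through the same achiral enol, so the racemate converges on one product. Regiochemistry is secured by the substrates: the donor has one acidic C–H, only the methyl side of the ketone can close a six-membered ring, and the saturated silyl-ether arm avoids a skipped dienone.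

Step 7
Reactants: 13 methyl (1S,6S)-6-[2-(TBSO)ethyl]-1-(4-methylpent-3-en-1-yl)-4-oxocyclohex-2-ene-1-carboxylate
Product: 14 methyl (1S,6S)-3-iodo-6-[2-(TBSO)ethyl]-1-(4-methylpent-3-en-1-yl)-4-oxocyclohex-2-ene-1-carboxylate
Conditions: I2, pyridine, DMAP (cat.), CH2Cl2, rt
Reagents that add atoms: iodine, II
Why: α-Iodination of the enone by a Baylis–Hillman-type sequence (amine conjugate addition at C6, iodination of the enolate at C5, elimination), a reaction known for 4,4-disubstituted cyclohexenones, while the isolated alkene adds iodine only reversibly.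

Step 8
Reactants: 14 methyl (1S,6S)-3-iodo-6-[2-(TBSO)ethyl]-1-(4-methylpent-3-en-1-yl)-4-oxocyclohex-2-ene-1-carboxylate; 15 (tributylstannyl)methanol
Product: 16 methyl (1S,6S)-3-(hydroxymethyl)-6-[2-(TBSO)ethyl]-1-(4-methylpent-3-en-1-yl)-4-oxocyclohex-2-ene-1-carboxylate
Conditions: Pd(PPh3)4 (5 mol %), toluene, 90 °C
Reagents that add atoms: none
Why: Stille cross-coupling of the α-iodoenone, in which the oxygen-bearing CH2 group transfers in preference to butyl and the zerovalent palladium catalyst leaves ester, silyl ether and alkenes alone.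

Step 9
Reactants: 16 methyl (1S,6S)-3-(hydroxymethyl)-6-[2-(TBSO)ethyl]-1-(4-methylpent-3-en-1-yl)-4-oxocyclohex-2-ene-1-carboxylate
Product: 17 methyl (1S,6S)-3-[(TBDPSO)methyl]-6-[2-(TBSO)ethyl]-1-(4-methylpent-3-en-1-yl)-4-oxocyclohex-2-ene-1-carboxylate
Conditions: TBDPSCl, imidazole, CH2Cl2, 0 °C to rt
Reagents that add atoms: tert-butyl(chloro)diphenylsilane, CC(C)(C)[Si](Cl)(c1ccccc1)c1ccccc1
Why: Silylation of the primary allylic alcohol with a group chosen to outlast the later acid removal of the primary TBS ether and to fall only to fluoride at the end.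

Step 10
Reactants: 17 methyl (1S,6S)-3-[(TBDPSO)methyl]-6-[2-(TBSO)ethyl]-1-(4-methylpent-3-en-1-yl)-4-oxocyclohex-2-ene-1-carboxylate
Product: 18 methyl (1S,4R,6S)-3-[(TBDPSO)methyl]-4-hydroxy-6-[2-(TBSO)ethyl]-1-(4-methylpent-3-en-1-yl)cyclohex-2-ene-1-carboxylate
Conditions: NaBH4, CeCl3·7H2O, MeOH, −78 °C
Reagents that add atoms: none
Why: Luche 1,2-reduction, in which hydride should add axially to C4 on the face anti to the pseudo-equatorial C2 side chain (the other face carries the axial ester), giving the 1,3-cis alcohol, which is the wrong C4 epimer for the relay and is therefore inverted in step 11.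

Step 11
Reactants: 18 methyl (1S,4R,6S)-3-[(TBDPSO)methyl]-4-hydroxy-6-[2-(TBSO)ethyl]-1-(4-methylpent-3-en-1-yl)cyclohex-2-ene-1-carboxylate; 19 (4-methylbenzenesulfonyl)acetic acid
Product: 20 methyl (1S,4S,6S)-3-[(TBDPSO)methyl]-6-[2-(TBSO)ethyl]-1-(4-methylpent-3-en-1-yl)-4-[(Ts-acetyl)oxy]cyclohex-2-ene-1-carboxylate
Conditions: PPh3, DIAD, toluene, 0 °C to rt
Reagents that add atoms: none
Why: Mitsunobu esterification with a strongly acidic carboxylic acid proceeds by SN2 inversion at C4 and puts the oxygen on the face cis to the homoprenyl group, SN2′ attack being disfavoured because C6 is neopentylic; should 18 prove to be the trans epimer, carbodiimide esterification with retention would give 20 instead.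

Step 12
Reactants: 20 methyl (1S,4S,6S)-3-[(TBDPSO)methyl]-6-[2-(TBSO)ethyl]-1-(4-methylpent-3-en-1-yl)-4-[(Ts-acetyl)oxy]cyclohex-2-ene-1-carboxylate
Product: 23 methyl (1S,2S,6R)-3-[(TBDPSO)methyl]-6-[2-(TBSO)ethyl]-1-(4-methylpent-3-en-1-yl)-2-(Ts-methyl)cyclohex-3-ene-1-carboxylate, via silyl ketene acetal 21 (not isolated), via silyl ester 22 (not isolated)
Conditions: N,O-bis(trimethylsilyl)acetamide, KOAc (10 mol %), toluene, 110 °C
Reagents that add atoms: none
Why: Decarboxylative Claisen rearrangement (Ireland–Claisen shift of an allyl sulfonylacetate, then acetate-triggered desilylation and loss of CO2), in which the suprafacial [3,3] shift of ketene acetal 21 carries carbon from the C4 oxygen to the same face of C6, setting C6 trans to the C2 side chain and creating C4=C5, before silyl ester 22 decarboxylates to the sulfone.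

Step 13
Reactants: 23 methyl (1S,2S,6R)-3-[(TBDPSO)methyl]-6-[2-(TBSO)ethyl]-1-(4-methylpent-3-en-1-yl)-2-(Ts-methyl)cyclohex-3-ene-1-carboxylate
Product: 24 methyl (1S,2S,6R)-3-[(TBDPSO)methyl]-6-(2-hydroxyethyl)-1-(4-methylpent-3-en-1-yl)-2-(Ts-methyl)cyclohex-3-ene-1-carboxylate
Conditions: PPTS, MeOH, rt
Reagents that add atoms: none
Why: Acid-catalysed methanolysis cleaves the unhindered primary TBS ether far faster than the TBDPS ether, and the doubly flanked ester on the quaternary carbon is expected not to lactonise under these mild conditions, 24 being oxidised without storage.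

Step 14
Reactants: 24 methyl (1S,2S,6R)-3-[(TBDPSO)methyl]-6-(2-hydroxyethyl)-1-(4-methylpent-3-en-1-yl)-2-(Ts-methyl)cyclohex-3-ene-1-carboxylate
Product: 25 methyl (1S,2S,6R)-3-[(TBDPSO)methyl]-1-(4-methylpent-3-en-1-yl)-6-(2-oxoethyl)-2-(Ts-methyl)cyclohex-3-ene-1-carboxylate
Conditions: TEMPO (cat.), PhI(OAc)2, CH2Cl2, rt
Reagents that add atoms: none
Why: Nitroxyl-catalysed oxidation of the primary alcohol to the aldehyde, to which sulfone, alkenes and silyl ether are inert.

Step 15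
Reactants: 25 methyl (1S,2S,6R)-3-[(TBDPSO)methyl]-1-(4-methylpent-3-en-1-yl)-6-(2-oxoethyl)-2-(Ts-methyl)cyclohex-3-ene-1-carboxylate; 26 isopropenylmagnesium bromide
Product: 27 methyl (1S,2S,6R)-3-[(TBDPSO)methyl]-6-(2-hydroxy-3-methylbut-3-en-1-yl)-1-(4-methylpent-3-en-1-yl)-2-(Ts-methyl)cyclohex-3-ene-1-carboxylate (both carbinol epimers)
Conditions: THF, −78 °C; cold aq. NH4Cl
Reagents that add atoms: none
Why: Grignard 1,2-addition to the aldehyde at low temperature outruns deprotonation next to the sulfone and attack on the hindered ester, the cold quench is meant to forestall lactonisation of the magnesium alkoxide, and the new carbinol centre may form as both epimers because it becomes sp2 in step 16.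

Step 16
Reactants: 27 methyl (1S,2S,6R)-3-[(TBDPSO)methyl]-6-(2-hydroxy-3-methylbut-3-en-1-yl)-1-(4-methylpent-3-en-1-yl)-2-(Ts-methyl)cyclohex-3-ene-1-carboxylate; 28 triethyl orthoacetate
Product: 30 methyl (1S,2S,6S)-3-[(TBDPSO)methyl]-6-[(2E)-6-ethoxy-3-methyl-6-oxohex-2-en-1-yl]-1-(4-methylpent-3-en-1-yl)-2-(Ts-methyl)cyclohex-3-ene-1-carboxylate, via ketene acetal 29 (not isolated)
Conditions: EtCO2H (cat.), neat 28, 140 °C, EtOH distilled off
Reagents that add atoms: none
Why: Johnson–Claisen orthoester rearrangement through ketene acetal 29, whose chair transition state with the B1 substituent equatorial gives the (E)-trisubstituted B2=B3 alkene and forms B4–B5, the fast orthoester exchange being expected to outpace lactonisation onto the hindered ester.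

Step 17
Reactants: 30 methyl (1S,2S,6S)-3-[(TBDPSO)methyl]-6-[(2E)-6-ethoxy-3-methyl-6-oxohex-2-en-1-yl]-1-(4-methylpent-3-en-1-yl)-2-(Ts-methyl)cyclohex-3-ene-1-carboxylate
Product: 31 methyl (1S,2S,6S)-3-[(TBDPSO)methyl]-6-[(2E)-3-methyl-6-oxohex-2-en-1-yl]-1-(4-methylpent-3-en-1-yl)-2-(Ts-methyl)cyclohex-3-ene-1-carboxylate
Conditions: iBu2AlH (1.1 equiv), CH2Cl2, −78 °C; aq. potassium sodium tartrate
Reagents that add atoms: none
Why: Partial reduction of the unhindered ethyl ester through its aluminium hemiacetal, stable at −78 °C, while the methyl ester on the fully substituted and doubly flanked C1 is far less accessible.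

Step 18
Reactants: 31 methyl (1S,2S,6S)-3-[(TBDPSO)methyl]-6-[(2E)-3-methyl-6-oxohex-2-en-1-yl]-1-(4-methylpent-3-en-1-yl)-2-(Ts-methyl)cyclohex-3-ene-1-carboxylate; 32 ethyl 2-[bis(2,2,2-trifluoroethoxy)phosphoryl]propanoate
Product: 33 methyl (1S,2S,6S)-3-[(TBDPSO)methyl]-6-[(2E,6Z)-8-ethoxy-3,7-dimethyl-8-oxoocta-2,6-dien-1-yl]-1-(4-methylpent-3-en-1-yl)-2-(Ts-methyl)cyclohex-3-ene-1-carboxylate
Conditions: KN(SiMe3)2, 18-crown-6, THF, −78 °C (32 deprotonated first, then 31 added)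
Reagents that add atoms: none
Why: Still–Gennari variant of the Horner–Wadsworth–Emmons reaction, in which the electron-poor phosphonate with a dissociated potassium ion eliminates quickly from the kinetic adduct to give the (Z)-2-methyl enoate, the base being consumed by the phosphonate before the sulfone-bearing aldehyde is introduced.

Step 19
Reactants: 33 methyl (1S,2S,6S)-3-[(TBDPSO)methyl]-6-[(2E,6Z)-8-ethoxy-3,7-dimethyl-8-oxoocta-2,6-dien-1-yl]-1-(4-methylpent-3-en-1-yl)-2-(Ts-methyl)cyclohex-3-ene-1-carboxylate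
Product: 34 methyl (1S,2S,6S)-3-[(TBDPSO)methyl]-6-[(2E,6Z)-8-hydroxy-3,7-dimethylocta-2,6-dien-1-yl]-1-(4-methylpent-3-en-1-yl)-2-(Ts-methyl)cyclohex-3-ene-1-carboxylate
Conditions: iBu2AlH (2.5 equiv), CH2Cl2, −78 °C; aq. potassium sodium tartrate
Reagents that add atoms: none
Why: 1,2-Reduction of the conjugated ester to the allylic alcohol by the aluminium hydride, which again spares the hindered C1 ester and keeps the Z geometry.

Step 20
Reactants: 34 methyl (1S,2S,6S)-3-[(TBDPSO)methyl]-6-[(2E,6Z)-8-hydroxy-3,7-dimethylocta-2,6-dien-1-yl]-1-(4-methylpent-3-en-1-yl)-2-(Ts-methyl)cyclohex-3-ene-1-carboxylate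
Product: 36 methyl (1S,2S,6S)-3-[(TBDPSO)methyl]-6-[(2E,6Z)-8-chloro-3,7-dimethylocta-2,6-dien-1-yl]-1-(4-methylpent-3-en-1-yl)-2-(Ts-methyl)cyclohex-3-ene-1-carboxylate, via mesylate 35 (not isolated)
Conditions: MsCl, 2,4,6-collidine, LiCl, DMF, 0 °C
Reagents that add atoms: lithium chloride, [Li+].[Cl-]
Why: Mesylation and in situ SN2 displacement by chloride convert the primary allylic alcohol into the chloride without allylic transposition or Z-to-E isomerisation.

Step 21
Reactants: 36 methyl (1S,2S,6S)-3-[(TBDPSO)methyl]-6-[(2E,6Z)-8-chloro-3,7-dimethylocta-2,6-dien-1-yl]-1-(4-methylpent-3-en-1-yl)-2-(Ts-methyl)cyclohex-3-ene-1-carboxylate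
Product: 37 methyl (1S,3E,7Z,11S,15S)-12-[(TBDPSO)methyl]-4,8-dimethyl-15-(4-methylpent-3-en-1-yl)-10-Ts-bicyclo[9.3.1]pentadeca-3,7,12-triene-15-carboxylate (both C10 epimers)
Conditions: KN(SiMe3)2 (1.2 equiv), THF, 0 °C, syringe-pump addition of 36 to about 1 mM
Reagents that add atoms: none
Why: Intramolecular SN2 alkylation of the α-sulfonyl carbanion (the only acidic C–H, since the ester has no α-hydrogen) on the primary allylic chloride under high dilution closes the 12-membered ring at B8–B9, a macrocyclisation type established for terpenoid carbocycles, and the sulfone-bearing centre is erased in step 22.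

Step 22
Reactants: 37 methyl (1S,3E,7Z,11S,15S)-12-[(TBDPSO)methyl]-4,8-dimethyl-15-(4-methylpent-3-en-1-yl)-10-Ts-bicyclo[9.3.1]pentadeca-3,7,12-triene-15-carboxylate
Product: 38 methyl (1S,3E,7Z,11S,15S)-12-[(TBDPSO)methyl]-4,8-dimethyl-15-(4-methylpent-3-en-1-yl)bicyclo[9.3.1]pentadeca-3,7,12-triene-15-carboxylate
Conditions: Na/Hg (5% sodium amalgam), Na2HPO4, MeOH/THF, −20 °C
Reagents that add atoms: none
Why: Reductive desulfonylation by single-electron transfer, which replaces C–S by C–H without moving any of the three double bonds because the sulfone sits on a non-allylic carbon.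

Step 23
Reactants: 38 methyl (1S,3E,7Z,11S,15S)-12-[(TBDPSO)methyl]-4,8-dimethyl-15-(4-methylpent-3-en-1-yl)bicyclo[9.3.1]pentadeca-3,7,12-triene-15-carboxylate
Product: 39 methyl (1S,3E,7Z,11S,15S)-12-(hydroxymethyl)-4,8-dimethyl-15-(4-methylpent-3-en-1-yl)bicyclo[9.3.1]pentadeca-3,7,12-triene-15-carboxylate
Conditions: Bu4NF, THF, rt
Reagents that add atoms: none
Why: Fluoride cleavage of the silyl ether, after which the free alcohol cannot lactonise onto the C1 ester because that would put the C4=C5 double bond at a bridgehead.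

Step 24
Reactants: 39 methyl (1S,3E,7Z,11S,15S)-12-(hydroxymethyl)-4,8-dimethyl-15-(4-methylpent-3-en-1-yl)bicyclo[9.3.1]pentadeca-3,7,12-triene-15-carboxylate
Product: 40 (1S,3E,7Z,11S,15S)-12-(hydroxymethyl)-4,8-dimethyl-15-(4-methylpent-3-en-1-yl)bicyclo[9.3.1]pentadeca-3,7,12-triene-15-carboxylic acid (CNP0267152.2)
Conditions: NaSEt, DMF, 80 °C; then aq. HCl to pH 3
Reagents that add atoms: none
Why: The ester carbonyl on the quaternary carbon is too hindered for saponification, so the methyl group is removed by SN2 attack of thiolate on O–CH3, which leaves the alkenes, the allylic alcohol and the three stereocentres untouched.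

Compound list
1 | dimethyl malonate | COC(=O)CC(=O)OC | starting material
2 | 5-bromo-2-methylpent-2-ene | CC(C)=CCCBr | starting material
3 | dimethyl 2-(4-methylpent-3-en-1-yl)malonate | CC(C)=CCCC(C(=O)OC)C(=O)OC | intermediate
4 | methyl 6-methylhept-5-enoate | CC(C)=CCCCC(=O)OC | intermediate
5 | methyl formate | COC=O | starting material
6 | methyl 2-formyl-6-methylhept-5-enoate (racemic) | CC(C)=CCCC(C=O)C(=O)OC | intermediate
7 | 3-[(tert-butyldimethylsilyl)oxy]propan-1-ol | OCCCO[Si](C)(C)C(C)(C)C | starting material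
8 | 3-[(tert-butyldimethylsilyl)oxy]propanal | O=CCCO[Si](C)(C)C(C)(C)C | intermediate
9 | 1-(triphenylphosphoranylidene)propan-2-one | CC(=O)C=P(c1ccccc1)(c1ccccc1)c1ccccc1 | starting material
10 | (3E)-6-[(tert-butyldimethylsilyl)oxy]hex-3-en-2-one | CC(=O)/C=C/CCO[Si](C)(C)C(C)(C)C | intermediate
11 | methyl (2S)-2-formyl-6-methyl-2-[(3S)-1-(TBSO)-5-oxohexan-3-yl]hept-5-enoate (keto aldehyde, not isolated) | CC(C)=CCC[C@](C=O)(C(=O)OC)[C@@H](CCO[Si](C)(C)C(C)(C)C)CC(C)=O | intermediate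
12 | methyl (1S,6S)-2-hydroxy-6-[2-(TBSO)ethyl]-1-(4-methylpent-3-en-1-yl)-4-oxocyclohexane-1-carboxylate (ketol, carbinol epimers, not isolated) | CC(C)=CCC[C@]1(C(=O)OC)[C@@H](CCO[Si](C)(C)C(C)(C)C)CC(=O)CC1O | intermediate
13 | methyl (1S,6S)-6-[2-(TBSO)ethyl]-1-(4-methylpent-3-en-1-yl)-4-oxocyclohex-2-ene-1-carboxylate | CC(C)=CCC[C@]1(C(=O)OC)[C@@H](CCO[Si](C)(C)C(C)(C)C)CC(=O)C=C1 | intermediate
14 | methyl (1S,6S)-3-iodo-6-[2-(TBSO)ethyl]-1-(4-methylpent-3-en-1-yl)-4-oxocyclohex-2-ene-1-carboxylate | CC(C)=CCC[C@]1(C(=O)OC)[C@@H](CCO[Si](C)(C)C(C)(C)C)CC(=O)C(I)=C1 | intermediate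
15 | (tributylstannyl)methanol | OC[Sn](CCCC)(CCCC)CCCC | starting material
16 | methyl (1S,6S)-3-(hydroxymethyl)-6-[2-(TBSO)ethyl]-1-(4-methylpent-3-en-1-yl)-4-oxocyclohex-2-ene-1-carboxylate | CC(C)=CCC[C@]1(C(=O)OC)[C@@H](CCO[Si](C)(C)C(C)(C)C)CC(=O)C(CO)=C1 | intermediate
17 | methyl (1S,6S)-3-[(TBDPSO)methyl]-6-[2-(TBSO)ethyl]-1-(4-methylpent-3-en-1-yl)-4-oxocyclohex-2-ene-1-carboxylate | CC(C)=CCC[C@]1(C(=O)OC)[C@@H](CCO[Si](C)(C)C(C)(C)C)CC(=O)C(CO[Si](c2ccccc2)(c2ccccc2)C(C)(C)C)=C1 | intermediate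
18 | methyl (1S,4R,6S)-3-[(TBDPSO)methyl]-4-hydroxy-6-[2-(TBSO)ethyl]-1-(4-methylpent-3-en-1-yl)cyclohex-2-ene-1-carboxylate | CC(C)=CCC[C@]1(C(=O)OC)[C@@H](CCO[Si](C)(C)C(C)(C)C)C[C@@H](O)C(CO[Si](c2ccccc2)(c2ccccc2)C(C)(C)C)=C1 | intermediate
19 | (4-methylbenzenesulfonyl)acetic acid | Cc1ccc(cc1)S(=O)(=O)CC(=O)O | starting material
20 | methyl (1S,4S,6S)-3-[(TBDPSO)methyl]-6-[2-(TBSO)ethyl]-1-(4-methylpent-3-en-1-yl)-4-[(Ts-acetyl)oxy]cyclohex-2-ene-1-carboxylate | CC(C)=CCC[C@]1(C(=O)OC)[C@@H](CCO[Si](C)(C)C(C)(C)C)C[C@H](OC(=O)CS(=O)(=O)c2ccc(C)cc2)C(CO[Si](c2ccccc2)(c2ccccc2)C(C)(C)C)=C1 | intermediate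
21 | O-trimethylsilyl ketene acetal of 20 (not isolated) | CC(C)=CCC[C@]1(C(=O)OC)[C@@H](CCO[Si](C)(C)C(C)(C)C)C[C@H](OC(O[Si](C)(C)C)=CS(=O)(=O)c2ccc(C)cc2)C(CO[Si](c2ccccc2)(c2ccccc2)C(C)(C)C)=C1 | intermediate
22 | trimethylsilyl ester of the rearranged 2-(cyclohexenyl)-2-Ts-acetic acid, ring centres as in 23 (not isolated) | CC(C)=CCC[C@]1(C(=O)OC)[C@@H](CCO[Si](C)(C)C(C)(C)C)CC=C(CO[Si](c2ccccc2)(c2ccccc2)C(C)(C)C)[C@@H]1C(C(=O)O[Si](C)(C)C)S(=O)(=O)c2ccc(C)cc2 | intermediate
23 | methyl (1S,2S,6R)-3-[(TBDPSO)methyl]-6-[2-(TBSO)ethyl]-1-(4-methylpent-3-en-1-yl)-2-(Ts-methyl)cyclohex-3-ene-1-carboxylate | CC(C)=CCC[C@]1(C(=O)OC)[C@@H](CCO[Si](C)(C)C(C)(C)C)CC=C(CO[Si](c2ccccc2)(c2ccccc2)C(C)(C)C)[C@@H]1CS(=O)(=O)c2ccc(C)cc2 | intermediate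
24 | methyl (1S,2S,6R)-3-[(TBDPSO)methyl]-6-(2-hydroxyethyl)-1-(4-methylpent-3-en-1-yl)-2-(Ts-methyl)cyclohex-3-ene-1-carboxylate | CC(C)=CCC[C@]1(C(=O)OC)[C@@H](CCO)CC=C(CO[Si](c2ccccc2)(c2ccccc2)C(C)(C)C)[C@@H]1CS(=O)(=O)c2ccc(C)cc2 | intermediate
25 | methyl (1S,2S,6R)-3-[(TBDPSO)methyl]-1-(4-methylpent-3-en-1-yl)-6-(2-oxoethyl)-2-(Ts-methyl)cyclohex-3-ene-1-carboxylate | CC(C)=CCC[C@]1(C(=O)OC)[C@@H](CC=O)CC=C(CO[Si](c2ccccc2)(c2ccccc2)C(C)(C)C)[C@@H]1CS(=O)(=O)c2ccc(C)cc2 | intermediate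
26 | isopropenylmagnesium bromide | CC(=C)[Mg]Br | starting material
27 | methyl (1S,2S,6R)-3-[(TBDPSO)methyl]-6-(2-hydroxy-3-methylbut-3-en-1-yl)-1-(4-methylpent-3-en-1-yl)-2-(Ts-methyl)cyclohex-3-ene-1-carboxylate (both carbinol epimers) | CC(C)=CCC[C@]1(C(=O)OC)[C@@H](CC(O)C(C)=C)CC=C(CO[Si](c2ccccc2)(c2ccccc2)C(C)(C)C)[C@@H]1CS(=O)(=O)c2ccc(C)cc2 | intermediate
28 | triethyl orthoacetate | CCOC(C)(OCC)OCC | starting material
29 | 1-ethoxyvinyl ether of 27 (mixed ketene acetal, not isolated) | CC(C)=CCC[C@]1(C(=O)OC)[C@@H](CC(OC(=C)OCC)C(C)=C)CC=C(CO[Si](c2ccccc2)(c2ccccc2)C(C)(C)C)[C@@H]1CS(=O)(=O)c2ccc(C)cc2 | intermediate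
30 | methyl (1S,2S,6S)-3-[(TBDPSO)methyl]-6-[(2E)-6-ethoxy-3-methyl-6-oxohex-2-en-1-yl]-1-(4-methylpent-3-en-1-yl)-2-(Ts-methyl)cyclohex-3-ene-1-carboxylate | CC(C)=CCC[C@]1(C(=O)OC)[C@@H](C/C=C(C)/CCC(=O)OCC)CC=C(CO[Si](c2ccccc2)(c2ccccc2)C(C)(C)C)[C@@H]1CS(=O)(=O)c2ccc(C)cc2 | intermediate
31 | methyl (1S,2S,6S)-3-[(TBDPSO)methyl]-6-[(2E)-3-methyl-6-oxohex-2-en-1-yl]-1-(4-methylpent-3-en-1-yl)-2-(Ts-methyl)cyclohex-3-ene-1-carboxylate | CC(C)=CCC[C@]1(C(=O)OC)[C@@H](C/C=C(C)/CCC=O)CC=C(CO[Si](c2ccccc2)(c2ccccc2)C(C)(C)C)[C@@H]1CS(=O)(=O)c2ccc(C)cc2 | intermediate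
32 | ethyl 2-[bis(2,2,2-trifluoroethoxy)phosphoryl]propanoate | CCOC(=O)C(C)P(=O)(OCC(F)(F)F)OCC(F)(F)F | starting material
33 | methyl (1S,2S,6S)-3-[(TBDPSO)methyl]-6-[(2E,6Z)-8-ethoxy-3,7-dimethyl-8-oxoocta-2,6-dien-1-yl]-1-(4-methylpent-3-en-1-yl)-2-(Ts-methyl)cyclohex-3-ene-1-carboxylate | CC(C)=CCC[C@]1(C(=O)OC)[C@@H](C/C=C(C)/CC/C=C(/C)C(=O)OCC)CC=C(CO[Si](c2ccccc2)(c2ccccc2)C(C)(C)C)[C@@H]1CS(=O)(=O)c2ccc(C)cc2 | intermediate
34 | methyl (1S,2S,6S)-3-[(TBDPSO)methyl]-6-[(2E,6Z)-8-hydroxy-3,7-dimethylocta-2,6-dien-1-yl]-1-(4-methylpent-3-en-1-yl)-2-(Ts-methyl)cyclohex-3-ene-1-carboxylate | CC(C)=CCC[C@]1(C(=O)OC)[C@@H](C/C=C(C)/CC/C=C(/C)CO)CC=C(CO[Si](c2ccccc2)(c2ccccc2)C(C)(C)C)[C@@H]1CS(=O)(=O)c2ccc(C)cc2 | intermediate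
35 | methanesulfonate of 34 (not isolated) | CC(C)=CCC[C@]1(C(=O)OC)[C@@H](C/C=C(C)/CC/C=C(/C)COS(C)(=O)=O)CC=C(CO[Si](c2ccccc2)(c2ccccc2)C(C)(C)C)[C@@H]1CS(=O)(=O)c2ccc(C)cc2 | intermediate
36 | methyl (1S,2S,6S)-3-[(TBDPSO)methyl]-6-[(2E,6Z)-8-chloro-3,7-dimethylocta-2,6-dien-1-yl]-1-(4-methylpent-3-en-1-yl)-2-(Ts-methyl)cyclohex-3-ene-1-carboxylate | CC(C)=CCC[C@]1(C(=O)OC)[C@@H](C/C=C(C)/CC/C=C(/C)CCl)CC=C(CO[Si](c2ccccc2)(c2ccccc2)C(C)(C)C)[C@@H]1CS(=O)(=O)c2ccc(C)cc2 | intermediate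
37 | methyl (1S,3E,7Z,11S,15S)-12-[(TBDPSO)methyl]-4,8-dimethyl-15-(4-methylpent-3-en-1-yl)-10-Ts-bicyclo[9.3.1]pentadeca-3,7,12-triene-15-carboxylate (both C10 epimers) | CC(C)=CCC[C@]1(C(=O)OC)[C@@H]2CC=C(CO[Si](c3ccccc3)(c3ccccc3)C(C)(C)C)[C@@H]1C(S(=O)(=O)c3ccc(C)cc3)C/C(C)=C\CC/C(C)=C/C2 | intermediate
38 | methyl (1S,3E,7Z,11S,15S)-12-[(TBDPSO)methyl]-4,8-dimethyl-15-(4-methylpent-3-en-1-yl)bicyclo[9.3.1]pentadeca-3,7,12-triene-15-carboxylate | CC(C)=CCC[C@]1(C(=O)OC)[C@@H]2CC=C(CO[Si](c3ccccc3)(c3ccccc3)C(C)(C)C)[C@@H]1CC/C(C)=C\CC/C(C)=C/C2 | intermediate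
39 | methyl (1S,3E,7Z,11S,15S)-12-(hydroxymethyl)-4,8-dimethyl-15-(4-methylpent-3-en-1-yl)bicyclo[9.3.1]pentadeca-3,7,12-triene-15-carboxylate | CC(C)=CCC[C@]1(C(=O)OC)[C@@H]2CC=C(CO)[C@@H]1CC/C(C)=C\CC/C(C)=C/C2 | intermediate
40 | (1S,3E,7Z,11S,15S)-12-(hydroxymethyl)-4,8-dimethyl-15-(4-methylpent-3-en-1-yl)bicyclo[9.3.1]pentadeca-3,7,12-triene-15-carboxylic acid (CNP0267152.2) | CC(C)=CCC[C@]1(C(=O)O)[C@@H]2CC=C(CO)[C@@H]1CC/C(C)=C\CC/C(C)=C/C2 | target

Total step count: 24. Longest linear sequence: 22 steps (steps 1–3, then 6–24).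

Steps most likely to fail

Step 6. The Michael addition of a fully substituted donor to a β-substituted enone may be slow, and control of both the enone face and the enol face may be incomplete, giving poor diastereo- or enantioselectivity; γ-deprotonation of the enone with loss of silanol may compete. The fallback gives the Michael step to a chiral metal enolate and separates it from the ring closure. It sets out from 6 and 10, which are combined with the divalent palladium aqua complex [Pd(BINAP)(H2O)2](OTf)2 (5–10 mol %) in THF at 0 °C (with the enantiomer of BINAP that gives 11). Under these conditions 1,3-dicarbonyl compounds add as chelated square-planar palladium enolates to β-substituted enones with control of both new centres. Keto aldehyde 11 is then isolated and closed and dehydrated with pyrrolidine and AcOH in toluene at 50 °C through ketol 12. The fallback rejoins the route at 13 and makes no compound outside the list (F0).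

Step 21. Oligomerisation, E2 loss of HCl or SN2′ attack may outrun the transannular closure, because the C2 and C6 arms lie on opposite faces of ring A and the nucleophilic carbon is next to a congested ring position. The fallback closes the ring at B7–B8 by a B-alkyl Suzuki–Miyaura coupling and needs no sulfone removal. It sets out from 23: deprotonation (n-BuLi, THF, −78 °C) and alkylation with (iodomethyl)tributylstannane give β-stannyl sulfone F4, which on warming in toluene eliminates the tin sulfinate to give the C6 vinyl compound F5. The C2 arm is then grown as in steps 13–17: PPTS in MeOH gives alcohol F6, TEMPO and PhI(OAc)2 give aldehyde F7, isopropenylmagnesium bromide gives carbinol F8, Johnson–Claisen rearrangement with 28 gives ethyl ester F9, and iBu2AlH at −78 °C gives aldehyde F10. Stork–Zhao olefination with Ph3P=C(I)CH3 (from ethyltriphenylphosphonium iodide, n-BuLi, I2, then NaN(SiMe3)2, THF, −78 °C) gives the (Z)-vinyl iodide F11. 9-BBN hydroborates only the monosubstituted vinyl group, and coupling with PdCl2(dppf), AsPh3 and Cs2CO3 in DMF/THF/H2O at high dilution retains the Z geometry. The fallback rejoins the route at 38.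

Step 12. The [3,3] shift may fail to reach the congested C6 terminus next to the quaternary carbon, so that the sulfonylacetate eliminates to a diene or loses CO2 without rearranging. The fallback moves the carbon by a [2,3] shift of a sulfonium ylide (Doyle–Kirmse reaction). It sets out from 18, which with bis(4-methylphenyl) disulfide and PBu3 gives, with inversion at C4, allyl sulfide F1. Ethyl diazoacetate with Rh2(OAc)4 (1 mol %) in CH2Cl2 forms the sulfonium ylide, whose suprafacial [2,3] shift places carbon on the same face of C6 and gives α-sulfanyl ester F2. Oxidation with (NH4)6Mo7O24·4H2O and H2O2 in EtOH gives α-sulfonyl ester F3, and Krapcho dealkoxycarbonylation (LiCl, wet DMSO, 140 °C) removes the ethyl ester. The fallback rejoins the route at 23.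

Further compounds
F0 | step 6 | none | none
F1 | step 12 | allyl sulfide: 4-[(4-methylphenyl)sulfanyl] analogue of 20 at C4, (1S,4S,6S) | CC(C)=CCC[C@]1(C(=O)OC)[C@@H](CCO[Si](C)(C)C(C)(C)C)C[C@H](Sc2ccc(C)cc2)C(CO[Si](c2ccccc2)(c2ccccc2)C(C)(C)C)=C1
F2 | step 12 | α-sulfanyl ester: 23 with C6–CH(S-4-tolyl)CO2Et in place of C6–CH2Ts (epimers at the new carbon) | CC(C)=CCC[C@]1(C(=O)OC)[C@@H](CCO[Si](C)(C)C(C)(C)C)CC=C(CO[Si](c2ccccc2)(c2ccccc2)C(C)(C)C)[C@@H]1C(Sc2ccc(C)cc2)C(=O)OCC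
F3 | step 12 | α-sulfonyl ester: 23 with C6–CH(Ts)CO2Et in place of C6–CH2Ts (epimers at the new carbon) | CC(C)=CCC[C@]1(C(=O)OC)[C@@H](CCO[Si](C)(C)C(C)(C)C)CC=C(CO[Si](c2ccccc2)(c2ccccc2)C(C)(C)C)[C@@H]1C(C(=O)OCC)S(=O)(=O)c2ccc(C)cc2
F4 | step 21 | β-stannyl sulfone: 23 with C6–CH(Ts)CH2SnBu3 (epimers at the sulfone carbon) | CC(C)=CCC[C@]1(C(=O)OC)[C@@H](CCO[Si](C)(C)C(C)(C)C)CC=C(CO[Si](c2ccccc2)(c2ccccc2)C(C)(C)C)[C@@H]1C(C[Sn](CCCC)(CCCC)CCCC)S(=O)(=O)c2ccc(C)cc2
F5 | step 21 | C6 vinyl compound: 23 with vinyl in place of CH2Ts | CC(C)=CCC[C@]1(C(=O)OC)[C@@H](CCO[Si](C)(C)C(C)(C)C)CC=C(CO[Si](c2ccccc2)(c2ccccc2)C(C)(C)C)[C@@H]1C=C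
F6 | step 21 | alcohol: C6 vinyl analogue of 24 | CC(C)=CCC[C@]1(C(=O)OC)[C@@H](CCO)CC=C(CO[Si](c2ccccc2)(c2ccccc2)C(C)(C)C)[C@@H]1C=C
F7 | step 21 | aldehyde: C6 vinyl analogue of 25 | CC(C)=CCC[C@]1(C(=O)OC)[C@@H](CC=O)CC=C(CO[Si](c2ccccc2)(c2ccccc2)C(C)(C)C)[C@@H]1C=C
F8 | step 21 | carbinol: C6 vinyl analogue of 27 (both carbinol epimers) | CC(C)=CCC[C@]1(C(=O)OC)[C@@H](CC(O)C(C)=C)CC=C(CO[Si](c2ccccc2)(c2ccccc2)C(C)(C)C)[C@@H]1C=C
F9 | step 21 | ethyl ester: C6 vinyl analogue of 30 | CC(C)=CCC[C@]1(C(=O)OC)[C@@H](C/C=C(C)/CCC(=O)OCC)CC=C(CO[Si](c2ccccc2)(c2ccccc2)C(C)(C)C)[C@@H]1C=C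
F10 | step 21 | aldehyde: C6 vinyl analogue of 31 | CC(C)=CCC[C@]1(C(=O)OC)[C@@H](C/C=C(C)/CCC=O)CC=C(CO[Si](c2ccccc2)(c2ccccc2)C(C)(C)C)[C@@H]1C=C
F11 | step 21 | (Z)-vinyl iodide: C6 vinyl compound with a (2E,6Z)-7-iodo-3-methylocta-2,6-dien-1-yl arm at C2 | CC(C)=CCC[C@]1(C(=O)OC)[C@@H](C/C=C(C)/CC/C=C(/C)I)CC=C(CO[Si](c2ccccc2)(c2ccccc2)C(C)(C)C)[C@@H]1C=C
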